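**Retrosynthetic overview**

The strategy rests on the only stereocentre, the sp3 carbon of the six-membered enolised trione ring that carries methyl and geranyl. It is stereogenic only because the two enol arms flanking it differ: one leads to the ring carbon bearing the CH2 bridge to the chromene, the other to the ring carbon bearing the acetyl group. Removing both leaves a mirror-symmetric 2-geranyl-2-methylcyclohexane-1,3,5-trione with two enantiotopic ring CH carbons.
Disconnections: the C-acetyl group comes off last; the bond between the bridging CH2 and the trione ring carbon is then cut, to be made by catalyst-controlled addition of the symmetric trione to an o-quinone methide released from a 6-(tosylmethyl)chromene. The chromene half goes back to hexanoylphloroglucinol, 3-methylbut-2-enal, formaldehyde and a sulfinate; the trione goes back to geranyl bromide, methyl 2-methylacetoacetate and an acetyl donor.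
Ring order: the trione carbocycle is closed first by intramolecular Claisen condensation, the pyran ring is fused onto the purchased benzene ring by oxa-6π electrocyclisation, the two ring systems are joined through the CH2 group, and no ring is formed afterwards.

Key step: step 7

Assumption: the sense of enantiotopic-site selection in step 7 cannot be predicted with confidence, so the squaramide is used as the pseudoenantiomer found to deliver the drawn adduct.

**Route**

Step 1
Reactants: 1 geranyl bromide [(2E)-1-bromo-3,7-dimethylocta-2,6-diene]; 2 methyl 2-methyl-3-oxobutanoate (methyl 2-methylacetoacetate)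
Product: 3 methyl (4E)-2-acetyl-2,5,9-trimethyldeca-4,8-dienoate (racemic)
Conditions: NaH (1.1 equiv), THF, 0 °C; then 1 (1.05 equiv), 0 °C to rt
Reagents that add atoms: none
Why: SN2 C-alkylation of the sodium enolate of the β-keto ester by the primary allylic bromide should give the quaternary carbon as a racemate (later made prochiral) and leaves the E alkene of the geranyl chain untouched.

Step 2
Reactants: 3 methyl (4E)-2-acetyl-2,5,9-trimethyldeca-4,8-dienoate
Product: 4 methyl (4E)-2,5,9-trimethyl-2-(3-oxobutanoyl)deca-4,8-dienoate (racemic)
Conditions: MgBr2·OEt2 (2.5 equiv), i-Pr2NEt (3 equiv), 1-acetyl-1H-benzotriazole (1.3 equiv), CH2Cl2, rt; 1 M HCl wash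
Reagents that add atoms: 1-acetyl-1H-benzotriazole, CC(=O)n1nnc2ccccc21
Why: magnesium chelation of the β-keto ester makes the methyl ketone, the only enolisable position of 3, acidic enough for soft enolisation by the amine, and the magnesium enolate is C-acetylated by the acyl benzotriazole in a crossed Claisen-type acylation, the new diketone being held as its magnesium chelate.

Step 3
Reactants: 4 methyl (4E)-2,5,9-trimethyl-2-(3-oxobutanoyl)deca-4,8-dienoate
Product: 5 2-[(2E)-3,7-dimethylocta-2,6-dienyl]-2-methylcyclohexane-1,3,5-trione (achiral; enolised in solution)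
Conditions: LiN(i-Pr)2 (3.0 equiv), THF, −78 °C to 0 °C; 1 M HCl to pH 2
Reagents that add atoms: none
Why: the terminal carbanion of the diketone dianion lies six atoms from the ester carbonyl, so an intramolecular Claisen (Dieckmann-type) condensation should close the cyclohexane-1,3,5-trione ring, driven by loss of methoxide and deprotonation of the acidic product, and the ring closure turns the racemic quaternary carbon into a prochiral one.

Step 4
Reactants: 6 phloroglucinol (benzene-1,3,5-triol); 7 hexanoyl chloride
Product: 8 1-(2,4,6-trihydroxyphenyl)hexan-1-one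
Conditions: AlCl3 (3.5 equiv), PhNO2/CH2Cl2, 0 °C to 40 °C; ice/1 M HCl
Reagents that add atoms: none
Why: Friedel–Crafts acylation of the strongly activated ring is expected to stop after one acyl group because the chelated aryl ketone deactivates the ring toward a second acylation.

Step 5
Reactants: 8 1-(2,4,6-trihydroxyphenyl)hexan-1-one; 9 3-methylbut-2-enal
Product: 11 1-(5,7-dihydroxy-2,2-dimethyl-2H-chromen-8-yl)hexan-1-one, via oxatriene quinone methide 10 (not isolated)
Conditions: 9 (1.2 equiv), ethylenediammonium diacetate (0.2 equiv), xylene, 130 °C; silica gel chromatography to remove the 6-acyl isomer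
Reagents that add atoms: none
Why: amine-salt-catalysed Knoevenagel-type condensation at a free ring carbon gives the 1-oxatriene 10, which closes to the 2H-pyran by oxa-6π electrocyclisation, closure through the oxygen next to the acyl-bearing carbon giving 11 and closure through the other oxygen giving the 6-acyl isomer that is separated.

Step 6
Reactants: 11 1-(5,7-dihydroxy-2,2-dimethyl-2H-chromen-8-yl)hexan-1-one
Product: 12 1-[5,7-dihydroxy-2,2-dimethyl-6-[(4-methylphenyl)sulfonylmethyl]-2H-chromen-8-yl]hexan-1-one
Conditions: aq. CH2O (37%, 3 equiv), TolSO2Na (4 equiv), AcOH/H2O, 40 °C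
Reagents that add atoms: formaldehyde, C=O; sodium p-toluenesulfinate, [Na+].[O-]S(=O)c1ccc(C)cc1
Why: hydroxymethylation of the single free, doubly activated ring carbon followed by acid-promoted loss of water gives a protonated quinone methide that the excess sulfinate should capture at sulfur, a Mannich-type three-component sulfonylmethylation.

Step 7
Reactants: 5 2-[(2E)-3,7-dimethylocta-2,6-dienyl]-2-methylcyclohexane-1,3,5-trione (2 equiv); 12 1-[5,7-dihydroxy-2,2-dimethyl-6-[(4-methylphenyl)sulfonylmethyl]-2H-chromen-8-yl]hexan-1-one
Product: 14 1-[6-[[(3S)-3-[(2E)-3,7-dimethylocta-2,6-dienyl]-2,4-dihydroxy-3-methyl-6-oxocyclohexa-1,4-dien-1-yl]methyl]-5,7-dihydroxy-2,2-dimethyl-2H-chromen-8-yl]hexan-1-one, via o-quinone methide 13 (not isolated)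
Conditions: N-[3,5-bis(trifluoromethyl)phenyl]squaramide of 9-amino-9-deoxy-epi-quinine or 9-amino-9-deoxy-epi-quinidine (the appropriate pseudoenantiomer for 14, C32H28F6N4O3, 10 mol%), 5% aq. NaHCO3 (3 equiv), CH2Cl2, 0 °C; then 0.5 M HCl to pH 3, excess 5 recovered
Reagents that add atoms: none
Why: Proposed new method: NaHCO3 ionises the phenol of 12 and p-toluenesulfinate leaves to give the acyl-stabilised o-quinone methide 13, while the quinuclidine nitrogen of the catalyst takes the acidic enol proton of 5 to give a chiral ammonium enolate and the squaramide NH pair hydrogen-bonds the quinone methide carbonyl, so that one ring CH carbon of the enolate adds 1,4 to the exocyclic methylene and the chromene ring regains its aromaticity. The closest known reaction type is the amine-squaramide-catalysed enantioselective conjugate addition of cyclic 1,3-diones to o-quinone methides released from 2-(arylsulfonylmethyl)phenols, taken together with catalytic desymmetrisations of prochiral 2,2-disubstituted cyclic 1,3-diones; new here is the use of such an addition to tell apart two enantiotopic nucleophilic carbons of a 2,2-disubstituted 1,3,5-trione. No ring closes in this step, which forms only the bond between the bridging CH2 and the trione ring carbon. The ring carbon bearing methyl and geranyl becomes the stereocentre under catalyst control: the geranyl chain shields one face of the planar enolate, so the electrophile held by the squaramide comes in over the methyl face and the chiral pocket places it above one of the two mirror-related CH carbons (the pseudoenantiomeric catalyst would place it above the other). The step needs enantiotopic-site selectivity and mono-addition, which are served by the mirror symmetry of 5 with exactly two equivalent nucleophilic carbons, by the single electrophilic carbon of 13, by the excess of 5 and by the greater hindrance and internal hydrogen bonding of the adduct. The adduct is held as its enolate under the weak base, which disfavours retro-Michael cleavage of the bridge and thus loss of enantiomeric purity.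

Step 8
Reactants: 14 1-[6-[[(3S)-3-[(2E)-3,7-dimethylocta-2,6-dienyl]-2,4-dihydroxy-3-methyl-6-oxocyclohexa-1,4-dien-1-yl]methyl]-5,7-dihydroxy-2,2-dimethyl-2H-chromen-8-yl]hexan-1-one
Product: 16 1-[6-[[(3R)-5-acetyl-3-[(2E)-3,7-dimethylocta-2,6-dienyl]-2,4-dihydroxy-3-methyl-6-oxocyclohexa-1,4-dien-1-yl]methyl]-5,7-dihydroxy-2,2-dimethyl-2H-chromen-8-yl]hexan-1-one (CNP0319887.1), via enol acetate 15 (not isolated)
Conditions: Ac2O (1.1 equiv), Et3N (1.2 equiv), 4-(dimethylamino)pyridine (0.3 equiv), CH2Cl2, 0 °C to rt; 0.5 M HCl wash
Reagents that add atoms: acetic anhydride, CC(=O)OC(C)=O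
Why: the trione enol, by far the most acidic and least encumbered hydroxyl (one phenol is chelated to the hexanoyl carbonyl and the other sits between two ortho substituents), should be acetylated first, after which 4-(dimethylamino)pyridine carries the acetyl group from oxygen to the one free ring carbon in the O-to-C acyl migration typical of 1,3-dione enol esters, the strongly acidic 2-acyl-1,3-dione being the thermodynamic sink and the stereocentre remaining untouched (its descriptor changes from S to R only because the substituent priorities change).

**Compound list**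

1 | geranyl bromide, (2E)-1-bromo-3,7-dimethylocta-2,6-diene | BrC/C=C(\C)CCC=C(C)C | starting material
2 | methyl 2-methyl-3-oxobutanoate | COC(=O)C(C)C(C)=O | starting material
3 | methyl (4E)-2-acetyl-2,5,9-trimethyldeca-4,8-dienoate (racemic) | COC(=O)C(C)(C/C=C(\C)CCC=C(C)C)C(C)=O | intermediate
4 | methyl (4E)-2,5,9-trimethyl-2-(3-oxobutanoyl)deca-4,8-dienoate (racemic) | COC(=O)C(C)(C/C=C(\C)CCC=C(C)C)C(=O)CC(C)=O | intermediate
5 | 2-[(2E)-3,7-dimethylocta-2,6-dienyl]-2-methylcyclohexane-1,3,5-trione (achiral, drawn as the triketo tautomer) | O=C1CC(=O)C(C)(C/C=C(\C)CCC=C(C)C)C(=O)C1 | intermediate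
6 | phloroglucinol | Oc1cc(O)cc(O)c1 | starting material
7 | hexanoyl chloride | CCCCCC(Cl)=O | starting material
8 | 1-(2,4,6-trihydroxyphenyl)hexan-1-one | CCCCCC(=O)c1c(O)cc(O)cc1O | intermediate
9 | 3-methylbut-2-enal | CC(C)=CC=O | starting material
10 | 2-hexanoyl-3,5-dihydroxy-6-(3-methylbut-2-en-1-ylidene)cyclohexa-2,4-dien-1-one (oxatriene, formed in the flask) | CCCCCC(=O)C1=C(O)C=C(O)C(=CC=C(C)C)C1=O | intermediate
11 | 1-(5,7-dihydroxy-2,2-dimethyl-2H-chromen-8-yl)hexan-1-one | CCCCCC(=O)c1c(O)cc(O)c2c1OC(C)(C)C=C2 | intermediate
12 | 1-[5,7-dihydroxy-2,2-dimethyl-6-[(4-methylphenyl)sulfonylmethyl]-2H-chromen-8-yl]hexan-1-one | CCCCCC(=O)c1c(O)c(CS(=O)(=O)c3ccc(C)cc3)c(O)c2c1OC(C)(C)C=C2 | intermediate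
13 | 8-hexanoyl-5-hydroxy-2,2-dimethyl-6-methylidene-2H-chromen-7(6H)-one (o-quinone methide, one tautomer drawn, formed in the flask) | CCCCCC(=O)C1=C2OC(C)(C)C=CC2=C(O)C(=C)C1=O | intermediate
14 | 1-[6-[[(3S)-3-[(2E)-3,7-dimethylocta-2,6-dienyl]-2,4-dihydroxy-3-methyl-6-oxocyclohexa-1,4-dien-1-yl]methyl]-5,7-dihydroxy-2,2-dimethyl-2H-chromen-8-yl]hexan-1-one | CCCCCC(=O)c1c(O)c(CC2=C(O)[C@@](C)(C/C=C(\C)CCC=C(C)C)C(O)=CC2=O)c(O)c2c1OC(C)(C)C=C2 | intermediate
15 | enol acetate of 14 at the enol oxygen next to the free ring CH, (3R) descriptor, same spatial arrangement (formed in the flask) | CCCCCC(=O)c1c(O)c(CC2=C(O)[C@@](C)(C/C=C(\C)CCC=C(C)C)C(OC(C)=O)=CC2=O)c(O)c2c1OC(C)(C)C=C2 | intermediate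
16 | 1-[6-[[(3R)-5-acetyl-3-[(2E)-3,7-dimethylocta-2,6-dienyl]-2,4-dihydroxy-3-methyl-6-oxocyclohexa-1,4-dien-1-yl]methyl]-5,7-dihydroxy-2,2-dimethyl-2H-chromen-8-yl]hexan-1-one (CNP0319887.1) | CCCCCC(=O)c1c(O)c(CC2=C(O)[C@@](C)(C/C=C(\C)CCC=C(C)C)C(O)=C(C(C)=O)C2=O)c(O)c2c1OC(C)(C)C=C2 | target

**Step count**

Total step count: 8. Longest linear sequence: 5 steps (steps 1, 2, 3, 7, 8, or equally steps 4, 5, 6, 7, 8).

**Steps most likely to fail**

Step 7 (proposed new method). The catalyst may discriminate poorly between the two enantiotopic ring carbons, an uncatalysed addition through the sodium enolate at the phase boundary may dilute the selectivity, or a second quinone methide may add to the remaining ring CH. The fallback uses only known chemistry and gives up catalyst control. Starting from 12 and 5 (2 equiv), the base-mediated quinone methide Michael addition is run without a chiral catalyst (5% aq. NaHCO3, Bu4NBr 10 mol%, CH2Cl2, 0 °C) and should give the racemic bridged adduct F1. The enantiomers of F1 are then separated by preparative chromatography on cellulose tris(3,5-dimethylphenylcarbamate) with an acidified eluent. The (S)-enantiomer is 14, where the route is rejoined, and the other enantiomer is set aside.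

Step 6. The benzylic cation may be captured by unreacted chromene faster than by sulfinate, giving the methylene-bridged bis-chromene, or the sulfone may ionise again during isolation. The fallback avoids a free cation in the presence of unreacted arene. Starting from 11, aminomethylation with N,N-dimethylmethyleneiminium iodide (CH2Cl2, rt; NaHCO3 wash) should give the Mannich base F2. Heating F2 with TolSO2Na in AcOH at 70 °C exchanges dimethylamine for the sulfinate through the quinone methide and returns to the route at 12.

Step 8. Acetylation may spread to the two phenols, or the base may trigger retro-Michael scission of the methylene bridge before the acetyl group has migrated to carbon. The fallback replaces chemoselective mono-acetylation by exhaustive acetylation followed by selective deacetylation. Starting from 14, excess Ac2O with pyridine and 4-(dimethylamino)pyridine (CH2Cl2, rt; aqueous work-up) should acetylate both phenols and install the C-acetyl group by the same migration, giving the bis(aryl acetate) of the target F3. Brief methanolysis (K2CO3, MeOH, 0 °C; then pH 3) removes the two aryl acetates, together with any enol acetate, while the triketone is protected as its enolate, and arrives at 16.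

**Further compounds**

F1 | step 7 | racemic 1-[6-[[3-[(2E)-3,7-dimethylocta-2,6-dienyl]-2,4-dihydroxy-3-methyl-6-oxocyclohexa-1,4-dien-1-yl]methyl]-5,7-dihydroxy-2,2-dimethyl-2H-chromen-8-yl]hexan-1-one | CCCCCC(=O)c1c(O)c(CC2=C(O)C(C)(C/C=C(\C)CCC=C(C)C)C(O)=CC2=O)c(O)c2c1OC(C)(C)C=C2
F2 | step 6 | 1-[6-(dimethylaminomethyl)-5,7-dihydroxy-2,2-dimethyl-2H-chromen-8-yl]hexan-1-one | CCCCCC(=O)c1c(O)c(CN(C)C)c(O)c2c1OC(C)(C)C=C2
F3 | step 8 | 5,7-di-O-acetyl derivative of 16 (both chromene phenols acetylated, (3R) stereocentre unchanged) | CCCCCC(=O)c1c(OC(C)=O)c(CC2=C(O)[C@@](C)(C/C=C(\C)CCC=C(C)C)C(O)=C(C(C)=O)C2=O)c(OC(C)=O)c2c1OC(C)(C)C=C2
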